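**Plan**
Retrosynthesis, cut 1: the three benzyl C–O bonds (two aryl ethers, one ester) are removed last by hydrogenolysis.
Cut 2: in ring B the C3'–C4' and C5'–C6' bonds, with CO2 and methanol added back. The C4' methoxyl and C5' hydrogen form a ketene acetal unit between C3' and C6', which are C3 and C6 of a 2-pyranone-3,5-dicarboxylate carrying ring A as its C5 aryl ester.
Cut 3: the pyranone C3–CO2Bn bond (carbonylation of C3–Br), then O1–C2 and C4–C5 (a malonyl unit on an aryl acetoacetate), then the acetoacetyl C–O bond to the ring A C4 oxygen.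
Forward: ring A is bought; the pyranone ring is built on its C4 oxygen (steps 1–2) and dressed (steps 3–5); ring B arises last by cycloaddition, CO2 loss and aromatisation (step 6); hydrogenolysis follows (step 7).
Stereochemistry: the target has no stereocentre; the two bridgehead centres of the cycloadduct are racemic and vanish on aromatisation.

Key step: step 6

Remark on the chemistry: ring A is numbered as the methyl benzoate (C1 CO2Me, C2 OH, C3 Me, C4 O-acyl, C5 H, C6 Me) and ring B with primes (C1' depside carbonyl carbon attached, C2' OH, C3' CO2H, C4' OMe, C5' H, C6' Me). The pyranone is numbered O1, C2 (lactone C=O), C3 to C6. Racemic bicyclic intermediates are drawn as one enantiomer.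

**Step 1**
Reactants: 1 methyl 2,4-dihydroxy-3,6-dimethylbenzoate; 2 2,2,6-trimethyl-4H-1,3-dioxin-4-one
Product: 4 methyl 2-hydroxy-3,6-dimethyl-4-[(3-oxobutanoyl)oxy]benzoate, via acetylketene 3 (not isolated)
Conditions: 2 (1.05 equiv), xylene, 130 °C, acetone distilled off
Reagents that add atoms: none
Why: Thermal retro-[4+2] fragmentation of the dioxinone releases acetylketene, which acetoacetylates the free C4 phenol of ring A (acylketene trapping), while the C2 hydroxyl, hydrogen-bonded to the methyl ester and flanked on both sides, should stay untouched; no stereocentre is formed.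

**Step 2**
Reactants: 4 methyl 2-hydroxy-3,6-dimethyl-4-[(3-oxobutanoyl)oxy]benzoate; 5 malonyl dichloride
Product: 6 3-hydroxy-4-(methoxycarbonyl)-2,5-dimethylphenyl 4-hydroxy-6-methyl-2-oxo-2H-pyran-5-carboxylate
Conditions: 5 (1.1 equiv), CH2Cl2, 0 °C to reflux, N2 stream to sweep out HCl
Reagents that add atoms: none
Why: Malonyl dichloride annulation of a 1,3-dicarbonyl compound, in which the acetoacetate enol is C-acylated at its central carbon and the acetyl enol oxygen then closes the lactone on the second acid chloride, giving the 4-hydroxy-2-pyranone with the aryl ester at C5; without base the chelated ring A phenol should not be acylated.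

**Step 3**
Reactants: 6 3-hydroxy-4-(methoxycarbonyl)-2,5-dimethylphenyl 4-hydroxy-6-methyl-2-oxo-2H-pyran-5-carboxylate
Product: 7 3-hydroxy-4-(methoxycarbonyl)-2,5-dimethylphenyl 3-bromo-4-hydroxy-6-methyl-2-oxo-2H-pyran-5-carboxylate
Conditions: NBS (1.0 equiv), CH2Cl2, 0 °C, dark
Reagents that add atoms: N-bromosuccinimide O=C1CCC(=O)N1Br
Why: Electrophilic bromination of the enolised beta-keto lactone at C3, the only nucleophilic ring carbon of the 4-hydroxy-2-pyranone, which should react far faster than the hydrogen-bonded, ester-deactivated ring A phenol.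

**Step 4**
Reactants: 7 3-hydroxy-4-(methoxycarbonyl)-2,5-dimethylphenyl 3-bromo-4-hydroxy-6-methyl-2-oxo-2H-pyran-5-carboxylate
Product: 8 3-(benzyloxy)-4-(methoxycarbonyl)-2,5-dimethylphenyl 4-(benzyloxy)-3-bromo-6-methyl-2-oxo-2H-pyran-5-carboxylate
Conditions: BnBr (2.5 equiv), K2CO3 (3 equiv), DMF, 25 to 50 °C
Reagents that add atoms: benzyl bromide BrCc1ccccc1
Why: Williamson etherification in which K2CO3 ionises the acidic pyranone 4-OH and the ring A phenol and both oxygens are benzylated, the pyranone anion reacting at O4 to keep the 2-pyranone, as is usual for 4-hydroxy-2-pyranones with alkyl halides and carbonate in a dipolar aprotic solvent.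

**Step 5**
Reactants: 8 3-(benzyloxy)-4-(methoxycarbonyl)-2,5-dimethylphenyl 4-(benzyloxy)-3-bromo-6-methyl-2-oxo-2H-pyran-5-carboxylate
Product: 9 3-benzyl 5-[3-(benzyloxy)-4-(methoxycarbonyl)-2,5-dimethylphenyl] 4-(benzyloxy)-6-methyl-2-oxo-2H-pyran-3,5-dicarboxylate
Conditions: CO (1 atm), BnOH (3 equiv), Pd(OAc)2 (5 mol %), Xantphos (6 mol %), Et3N (2 equiv), toluene, 80 °C
Reagents that add atoms: carbon monoxide [C-]#[O+]; benzyl alcohol OCc1ccccc1
Why: Palladium-catalysed alkoxycarbonylation of an alkenyl bromide, in which the electron-poor C3–Br bond adds to zerovalent palladium, CO inserts and benzyl alcohol cleaves the acylpalladium bromide to the benzyl ester while triethylamine takes up HBr; with benzyl alcohol as nucleophile any ether exchange at C4 is degenerate.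

**Step 6**
Reactants: 9 3-benzyl 5-[3-(benzyloxy)-4-(methoxycarbonyl)-2,5-dimethylphenyl] 4-(benzyloxy)-6-methyl-2-oxo-2H-pyran-3,5-dicarboxylate; 10 1,1-dimethoxyethene
Product: 13 benzyl 2-(benzyloxy)-3-{[3-(benzyloxy)-4-(methoxycarbonyl)-2,5-dimethylphenoxy]carbonyl}-6-methoxy-4-methylbenzoate, via bicyclic lactone 11 (not isolated), via dimethoxycyclohexadiene 12 (not isolated)
Conditions: 10 (8 equiv), toluene, 110 °C, sealed tube
Reagents that add atoms: none
Why: The pyranone diene C3=C4–C5=C6, made electron-poor by the C3 benzyl ester, the C5 aryl ester and the lactone carbonyl, should take up the electron-rich ketene acetal in an inverse-electron-demand Diels–Alder reaction, concerted but asynchronous or stepwise through a zwitterion of the same orientation, forming C5'–C6' (acetal CH2 to pyranone C6) and C3'–C4' (acetal carbon to pyranone C3) to give the 2-oxabicyclo[2.2.2]octenone 11. Retro-Diels–Alder loss of CO2 from 11 gives the dimethoxycyclohexadiene 12, which loses methanol across C4'–C5' to aromatise; the closest known reaction is the annulation of 2-pyranone-3-carboxylates and 2-pyranone-5-carboxylates with 1,1-dimethoxyethene to aryl methyl ethers. Ring B closes by [4+2] cycloaddition, the four diene carbons of the pyranone and the two alkene carbons of the acetal becoming the six-membered carbocycle. The two bridgehead stereocentres of 11 are fixed relative to each other by the bicycle, arise as a racemate and are destroyed on aromatisation, so no stereocontrol is needed. The step needs one regiochemistry, methoxyl next to the benzyl ester, and the substrate secures it: the nucleophilic CH2 attacks C6, the terminus beta to the C5 ester and vinylogous to the C3 ester and lactone carbonyl, so the acetal carbon must end on C3. Benzyl protection of both hydroxyls keeps acidic OH groups away from the acetal, and the excess acetal takes up the liberated methanol.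

**Step 7**
Reactants: 13 benzyl 2-(benzyloxy)-3-{[3-(benzyloxy)-4-(methoxycarbonyl)-2,5-dimethylphenoxy]carbonyl}-6-methoxy-4-methylbenzoate
Product: 14 2-hydroxy-3-{[3-hydroxy-4-(methoxycarbonyl)-2,5-dimethylphenoxy]carbonyl}-6-methoxy-4-methylbenzoic acid
Conditions: H2 (1 atm), Pd on carbon (10 wt % Pd), EtOAc, 25 °C
Reagents that add atoms: none
Why: Heterogeneous hydrogenolysis should cleave the two benzyl aryl ethers and the benzyl ester, while the depside aryl ester, the methyl ester and the aryl methyl ether are inert to H2 over Pd.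

**Compound list**
1 | methyl 2,4-dihydroxy-3,6-dimethylbenzoate | COC(=O)c1c(C)cc(O)c(C)c1O | starting material
2 | 2,2,6-trimethyl-4H-1,3-dioxin-4-one | CC1=CC(=O)OC(C)(C)O1 | starting material
3 | acetylketene (buta-1-ene-1,3-dione) | CC(=O)C=C=O | intermediate (not isolated)
4 | methyl 2-hydroxy-3,6-dimethyl-4-[(3-oxobutanoyl)oxy]benzoate | COC(=O)c1c(C)cc(OC(=O)CC(C)=O)c(C)c1O | intermediate
5 | malonyl dichloride (propanedioyl dichloride) | O=C(Cl)CC(Cl)=O | starting material
6 | 3-hydroxy-4-(methoxycarbonyl)-2,5-dimethylphenyl 4-hydroxy-6-methyl-2-oxo-2H-pyran-5-carboxylate | COC(=O)c1c(C)cc(OC(=O)C2=C(C)OC(=O)C=C2O)c(C)c1O | intermediate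
7 | 3-hydroxy-4-(methoxycarbonyl)-2,5-dimethylphenyl 3-bromo-4-hydroxy-6-methyl-2-oxo-2H-pyran-5-carboxylate | COC(=O)c1c(C)cc(OC(=O)C2=C(C)OC(=O)C(Br)=C2O)c(C)c1O | intermediate
8 | 3-(benzyloxy)-4-(methoxycarbonyl)-2,5-dimethylphenyl 4-(benzyloxy)-3-bromo-6-methyl-2-oxo-2H-pyran-5-carboxylate | COC(=O)c1c(C)cc(OC(=O)C2=C(C)OC(=O)C(Br)=C2OCc2ccccc2)c(C)c1OCc1ccccc1 | intermediate
9 | 3-benzyl 5-[3-(benzyloxy)-4-(methoxycarbonyl)-2,5-dimethylphenyl] 4-(benzyloxy)-6-methyl-2-oxo-2H-pyran-3,5-dicarboxylate | COC(=O)c1c(C)cc(OC(=O)C2=C(C)OC(=O)C(C(=O)OCc3ccccc3)=C2OCc2ccccc2)c(C)c1OCc1ccccc1 | intermediate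
10 | 1,1-dimethoxyethene | C=C(OC)OC | starting material
11 | 4-benzyl 6-[3-(benzyloxy)-4-(methoxycarbonyl)-2,5-dimethylphenyl] 5-(benzyloxy)-8,8-dimethoxy-1-methyl-3-oxo-2-oxabicyclo[2.2.2]oct-5-ene-4,6-dicarboxylate (racemic) | C[C@@]12OC(=O)[C@@](C(=O)OCc3ccccc3)(C(OCc3ccccc3)=C1C(=O)Oc1cc(C)c(C(=O)OC)c(OCc3ccccc3)c1C)C(OC)(OC)C2 | intermediate (not isolated)
12 | 1-benzyl 3-[3-(benzyloxy)-4-(methoxycarbonyl)-2,5-dimethylphenyl] 2-(benzyloxy)-6,6-dimethoxy-4-methylcyclohexa-1,3-diene-1,3-dicarboxylate | CC1=C(C(=O)Oc2cc(C)c(C(=O)OC)c(OCc3ccccc3)c2C)C(OCc2ccccc2)=C(C(=O)OCc2ccccc2)C(OC)(OC)C1 | intermediate (not isolated)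
13 | benzyl 2-(benzyloxy)-3-{[3-(benzyloxy)-4-(methoxycarbonyl)-2,5-dimethylphenoxy]carbonyl}-6-methoxy-4-methylbenzoate | COC(=O)c1c(C)cc(OC(=O)c2c(C)cc(OC)c(C(=O)OCc3ccccc3)c2OCc2ccccc2)c(C)c1OCc1ccccc1 | intermediate
14 | 2-hydroxy-3-{[3-hydroxy-4-(methoxycarbonyl)-2,5-dimethylphenoxy]carbonyl}-6-methoxy-4-methylbenzoic acid | COC(=O)c1c(C)cc(OC(=O)c2c(C)cc(OC)c(C(=O)O)c2O)c(C)c1O | target

**Count and risks**
Total steps: 7. Longest linear sequence: 7 steps, from 1 to 14.

Step 6 is the most likely to fail. The fully substituted diene is crowded at both termini and its 4-benzyloxy group donates into the ring, so cycloaddition may be slow. The acetal could then add in conjugate fashion at C4 with loss of benzyl alcohol, or the dimethoxy diene could stall before losing methanol. The fallback sets out from 9 and uses an alkyne dienophile of the same polarity, so that aromatisation needs only CO2 loss. Methoxyethyne F1 would be made from chloroacetaldehyde dimethyl acetal with NaNH2 in liquid NH3 and heated with 9 in toluene in a sealed tube. Its CH terminus should bond to C6 and its methoxy carbon to C3, giving the 2-oxabicyclo[2.2.2]octadienone F2, which extrudes CO2 and comes back to the route at 13.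

Step 5 is second. Benzyl alcohol and amine may cleave the C5 aryl ester of the electrophilic pyranone, which would detach ring A. Insertion at the crowded C3–palladium bond may also be slow enough that the bromide is simply reduced. The fallback sets out from 8 and moves the carbonylation behind the cycloaddition; 3-bromo-2-pyranone-5-carboxylates are reactive dienes toward electron-rich alkenes. Heating 8 with 10 should lead through the bromo bicyclic lactone F3 and the bromo dimethoxycyclohexadiene F4 to the aryl bromide 3-(benzyloxy)-4-(methoxycarbonyl)-2,5-dimethylphenyl 2-(benzyloxy)-3-bromo-4-methoxy-6-methylbenzoate F5. F5 is a robust arene and would be benzyloxycarbonylated (CO, BnOH, Pd(OAc)2, Xantphos, Et3N, toluene, 100 °C), coming back to the route at 13.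

Step 2 is third. Self-condensation of malonyl dichloride, a second annulation on the product, or acylation of the ring A phenol may outrun C-acylation of the weakly nucleophilic aryl acetoacetate enol. The fallback sets out from 4 and builds the ring in two controlled stages. C-acylation of the magnesium chelate of 4 (MgCl2, pyridine, CH2Cl2, 0 °C) with methyl 3-chloro-3-oxopropanoate should give the open-chain triketo ester methyl 4-{[2-acetyl-5-methoxy-3,5-dioxopentanoyl]oxy}-2-hydroxy-3,6-dimethylbenzoate F6. Acid-catalysed lactonisation of F6 (TsOH, toluene, 80 °C, methanol distilled off) through the acetyl enol oxygen then comes back to the route at 6.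

**Further compounds**
F1 | step 6 | methoxyethyne | COC#C
F2 | step 6 | 4-benzyl 6-[3-(benzyloxy)-4-(methoxycarbonyl)-2,5-dimethylphenyl] 5-(benzyloxy)-8-methoxy-1-methyl-3-oxo-2-oxabicyclo[2.2.2]octa-5,7-diene-4,6-dicarboxylate (racemic) | C[C@@]12OC(=O)[C@@](C(=O)OCc3ccccc3)(C(OCc3ccccc3)=C1C(=O)Oc1cc(C)c(C(=O)OC)c(OCc3ccccc3)c1C)C(OC)=C2
F3 | step 5 | 3-(benzyloxy)-4-(methoxycarbonyl)-2,5-dimethylphenyl 5-(benzyloxy)-4-bromo-8,8-dimethoxy-1-methyl-3-oxo-2-oxabicyclo[2.2.2]oct-5-ene-6-carboxylate (racemic) | C[C@@]12OC(=O)[C@@](Br)(C(OCc3ccccc3)=C1C(=O)Oc1cc(C)c(C(=O)OC)c(OCc3ccccc3)c1C)C(OC)(OC)C2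
F4 | step 5 | 3-(benzyloxy)-4-(methoxycarbonyl)-2,5-dimethylphenyl 6-(benzyloxy)-5-bromo-4,4-dimethoxy-2-methylcyclohexa-1,5-diene-1-carboxylate | CC1=C(C(=O)Oc2cc(C)c(C(=O)OC)c(OCc3ccccc3)c2C)C(OCc2ccccc2)=C(Br)C(OC)(OC)C1
F5 | step 5 | 3-(benzyloxy)-4-(methoxycarbonyl)-2,5-dimethylphenyl 2-(benzyloxy)-3-bromo-4-methoxy-6-methylbenzoate | COC(=O)c1c(C)cc(OC(=O)c2c(C)cc(OC)c(Br)c2OCc2ccccc2)c(C)c1OCc1ccccc1
F6 | step 2 | methyl 4-{[2-acetyl-5-methoxy-3,5-dioxopentanoyl]oxy}-2-hydroxy-3,6-dimethylbenzoate (racemic, enolisable methine) | COC(=O)CC(=O)C(C(C)=O)C(=O)Oc1cc(C)c(C(=O)OC)c(O)c1C
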